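**Plan**

- Retrosynthesis: the phenol is freed last from its benzyl ether. The oxolan-2-one is then traced back to a seven-membered lactone, a 4,7-dihydrooxepin-2(3H)-one, in which a CH=CH–CH2 tether lies between C4 and the ring oxygen. Next the C3–C4 bond is cut, and after that the C3–benzyl bond, the alkene, the lactone C–O bond and the allylic ether C–O bond.
- Feature used: C3 of the oxolan-2-one is an enolisable ester carbon that carries oxygen, and C4 is its neighbour with a CH2–O arm. The C3–C4 bond can therefore be the σ bond made in a [2,3]-Wittig shift from the C3 oxygen to an allyl terminus, the ester oxygen being tied to the other end of the allyl unit.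
- Forward ring order: 1,4-dioxan-2-one (temporary six-membered ring) → seven-membered lactone (closed by the C3–C4 bond, tertiary hydroxyl released) → oxolan-2-one (tether leaves as ethylene glycol).
- Stereochemistry: one C–O stereocentre (C5 of the dioxanone, R) is set by an enantioselective palladium-catalysed etherification. The ring-constrained shift with an E alkene transfers it to both target centres, and the original centre becomes sp2.

Key step: step 6

Assumption: in the palladium-catalysed alcohol addition to 2-ethenyloxirane the (S,S)-ligand is taken to give the R ether; if the sense is the opposite, the (R,R)-ligand is used and nothing else changes.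

**Route**

Step 1
Reactants: 1 2-ethenyloxirane (racemic); 2 methyl glycolate
Product: 3 methyl 2-{[(2R)-1-hydroxybut-3-en-2-yl]oxy}acetate
Conditions: Pd2(dba)3·CHCl3 (1 mol %), (S,S)-DACH-phenyl bisphosphine ligand N,N'-[(1S,2S)-cyclohexane-1,2-diyl]bis[2-(diphenylphosphanyl)benzamide] (3 mol %), Et3B (2 mol %), CH2Cl2, rt
Reagents that add atoms: none
Why: Zerovalent palladium opens the vinyl epoxide to an equilibrating π-allyl alkoxide, and the boron-bound alkoxide delivers the glycolate oxygen to the internal allyl carbon inside the chiral pocket (dynamic kinetic asymmetric allylic etherification), which should set the single stereocentre as R and leave the primary hydroxyl free.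

Step 2
Reactants: 3 methyl 2-{[(2R)-1-hydroxybut-3-en-2-yl]oxy}acetate
Product: 4 (5R)-5-ethenyl-1,4-dioxan-2-one
Conditions: camphor-10-sulfonic acid (5 mol %), toluene, 80 °C, 4 Å molecular sieves
Reagents that add atoms: none
Why: Acid-catalysed intramolecular transesterification (6-exo-trig lactonisation) of the hydroxy ester is driven by removal of methanol and does not touch the allylic ether stereocentre.

Step 3
Reactants: 4 (5R)-5-ethenyl-1,4-dioxan-2-one; 5 4-allyl-1,2-dimethoxybenzene (methyl eugenol)
Product: 6 (5R)-5-[(1E)-3-(3,4-dimethoxyphenyl)prop-1-en-1-yl]-1,4-dioxan-2-one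
Conditions: 5 (3 equiv), second-generation Grubbs catalyst RuCl2(=CHPh)(PCy3)(H2IMes) (5 mol %), 1,4-benzoquinone (10 mol %), CH2Cl2, 40 °C
Reagents that add atoms: none
Why: Olefin cross metathesis between the hindered allylic-ether vinyl group and an excess of the readily dimerising allylarene should give the E-disubstituted alkene, with benzoquinone suppressing migration of the double bond into conjugation.

Step 4
Reactants: 7 [4-(benzyloxy)-3-methoxyphenyl]methanol
Product: 8 1-(benzyloxy)-4-(bromomethyl)-2-methoxybenzene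
Conditions: PBr3 (0.4 equiv), Et2O, 0 °C; used crude
Reagents that add atoms: phosphorus tribromide, BrP(Br)Br
Why: Substitution of an electron-rich benzylic alcohol through its bromophosphite (bromination with PBr3) gives the reactive benzylic bromide.

Step 5
Reactants: 6 (5R)-5-[(1E)-3-(3,4-dimethoxyphenyl)prop-1-en-1-yl]-1,4-dioxan-2-one; 8 1-(benzyloxy)-4-(bromomethyl)-2-methoxybenzene
Product: 10 (5R)-3-{[4-(benzyloxy)-3-methoxyphenyl]methyl}-5-[(1E)-3-(3,4-dimethoxyphenyl)prop-1-en-1-yl]-1,4-dioxan-2-one (both C3 epimers), via lithium enolate 9 (not isolated)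
Conditions: LiN(SiMe3)2 (1.05 equiv) added to 6 and 8 (1.2 equiv), THF/DMPU, −78 °C
Reagents that add atoms: none
Why: Kinetic lactone enolate alkylation with the bromide already present should give C-benzylation at C3 before the enolate can rearrange; the configuration at C3 is irrelevant because this centre becomes trigonal again in step 6, and C5 is untouched.

Step 6
Reactants: 10 (5R)-3-{[4-(benzyloxy)-3-methoxyphenyl]methyl}-5-[(1E)-3-(3,4-dimethoxyphenyl)prop-1-en-1-yl]-1,4-dioxan-2-one
Product: 13 (3S,4S)-3-{[4-(benzyloxy)-3-methoxyphenyl]methyl}-4-[(3,4-dimethoxyphenyl)methyl]-3-hydroxy-4,7-dihydrooxepin-2(3H)-one, via potassium enolate 11 (not isolated), via potassium alkoxide 12 (not isolated)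
Conditions: KN(SiMe3)2 (1.2 equiv), THF (0.02 M), −78 → −20 °C; AcOH, −78 °C
Reagents that add atoms: none
Why: Proposed new method: deprotonation at C3 gives a ring-fixed enolate whose carbanion carbon stands 1,3 across O4 to the alkenyl-bearing C5, so a concerted suprafacial [2,3]-Wittig shift (six electrons, five-centre array C3–O4–C5–CH=CH) can form the C3–C bond while O4–C5 breaks; the closest known reactions are the ester-enolate [2,3]-Wittig rearrangement of open-chain α-allyloxy esters and the [2,3]-Wittig ring contractions of macrocyclic allylic ethers. The seven-membered lactone is closed as a one-atom ring expansion of the dioxanone through a bicyclo[3.2.1]-like transition state in which the axial alkenyl group on C5 bridges to the axial lobe of C3. The quaternary carbinol centre is controlled by C5, because the alkenyl group can reach only the enolate face on which it stands. The adjacent tertiary centre is controlled by the E geometry together with the tether, which admits only the rotamer that ends as a cis ring alkene and so exposes one alkene face, placing the arylmethyl group exo and cis to the new hydroxyl. The former stereocentre becomes sp2 and the oxygen on C3 is released as the free alkoxide, so one easily set C–O centre is traded for the quaternary/tertiary pair. The step needs the [2,3] shift to win over the 1,2 shift and over intermolecular ester condensation, which low temperature and dilution should secure, and a Claisen path is excluded because the ester oxygen is not allylic.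

Step 7
Reactants: 13 (3S,4S)-3-{[4-(benzyloxy)-3-methoxyphenyl]methyl}-4-[(3,4-dimethoxyphenyl)methyl]-3-hydroxy-4,7-dihydrooxepin-2(3H)-one
Product: 16 (3S,4S)-3-{[4-(benzyloxy)-3-methoxyphenyl]methyl}-4-[(3,4-dimethoxyphenyl)methyl]-3-hydroxyoxolan-2-one (O-benzyltrachelogenin), via ozonide 14 (not isolated), via hydroxyethyl ester 15 (not isolated)
Conditions: O3, CH2Cl2, −78 °C (Sudan Red 7B end point); then NaBH4, MeOH, −78 → 0 °C; pH 7 buffer work-up
Reagents that add atoms: ozone, [O-][O+]=O
Why: Ozonolysis of the only alkene, borohydride reduction of the ozonide to the primary alcohol on C4 and to a 2-hydroxyethyl ester, and translactonisation of the resulting 1,4-hydroxy ester (5-exo-trig) should give the five-membered lactone with loss of the tether as ethylene glycol, no stereocentre being touched.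

Step 8
Reactants: 16 (3S,4S)-3-{[4-(benzyloxy)-3-methoxyphenyl]methyl}-4-[(3,4-dimethoxyphenyl)methyl]-3-hydroxyoxolan-2-one
Product: 17 trachelogenin, (3S,4S)-4-[(3,4-dimethoxyphenyl)methyl]-3-hydroxy-3-[(4-hydroxy-3-methoxyphenyl)methyl]oxolan-2-one
Conditions: H2 (1 atm), 10% Pd/C, EtOAc, rt
Reagents that add atoms: none
Why: Hydrogenolysis of the phenolic benzyl ether over palladium should be selective because the molecule holds no other benzylic carbon–oxygen bond.

**Compound list**

1 | 2-ethenyloxirane (racemic) | C=CC1CO1 | starting material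
2 | methyl glycolate | COC(=O)CO | starting material
3 | methyl 2-{[(2R)-1-hydroxybut-3-en-2-yl]oxy}acetate | COC(=O)CO[C@H](C=C)CO | intermediate
4 | (5R)-5-ethenyl-1,4-dioxan-2-one | O=C1CO[C@H](C=C)CO1 | intermediate
5 | 4-allyl-1,2-dimethoxybenzene (methyl eugenol) | C=CCc1ccc(OC)c(OC)c1 | starting material
6 | (5R)-5-[(1E)-3-(3,4-dimethoxyphenyl)prop-1-en-1-yl]-1,4-dioxan-2-one | O=C1CO[C@H](/C=C/Cc2ccc(OC)c(OC)c2)CO1 | intermediate
7 | [4-(benzyloxy)-3-methoxyphenyl]methanol | OCc1ccc(OCc2ccccc2)c(OC)c1 | starting material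
8 | 1-(benzyloxy)-4-(bromomethyl)-2-methoxybenzene | BrCc1ccc(OCc2ccccc2)c(OC)c1 | intermediate
9 | lithium enolate of 6 | [Li+].[O-]C1=CO[C@H](/C=C/Cc2ccc(OC)c(OC)c2)CO1 | intermediate (not isolated)
10 | (5R)-3-{[4-(benzyloxy)-3-methoxyphenyl]methyl}-5-[(1E)-3-(3,4-dimethoxyphenyl)prop-1-en-1-yl]-1,4-dioxan-2-one, both C3 epimers | O=C1OC[C@@H](/C=C/Cc2ccc(OC)c(OC)c2)OC1Cc1ccc(OCc2ccccc2)c(OC)c1 | intermediate
11 | potassium enolate of 10 | [K+].[O-]C1=C(Cc2ccc(OCc3ccccc3)c(OC)c2)O[C@H](/C=C/Cc2ccc(OC)c(OC)c2)CO1 | intermediate (not isolated)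
12 | potassium alkoxide of 13 | [K+].COc1cc(C[C@@]2([O-])C(=O)OCC=C[C@@H]2Cc2ccc(OC)c(OC)c2)ccc1OCc1ccccc1 | intermediate (not isolated)
13 | (3S,4S)-3-{[4-(benzyloxy)-3-methoxyphenyl]methyl}-4-[(3,4-dimethoxyphenyl)methyl]-3-hydroxy-4,7-dihydrooxepin-2(3H)-one (cis ring alkene) | COc1cc(C[C@@]2(O)C(=O)OCC=C[C@@H]2Cc2ccc(OC)c(OC)c2)ccc1OCc1ccccc1 | intermediate
14 | ozonide (1,2,4-trioxolane) of 13 | COc1cc(C[C@@]2(O)C(=O)OCC3OOC(O3)[C@@H]2Cc2ccc(OC)c(OC)c2)ccc1OCc1ccccc1 | intermediate (not isolated)
15 | 2-hydroxyethyl (2S,3S)-2-{[4-(benzyloxy)-3-methoxyphenyl]methyl}-3-[(3,4-dimethoxyphenyl)methyl]-2,4-dihydroxybutanoate | COc1cc(C[C@@](O)(C(=O)OCCO)[C@H](CO)Cc2ccc(OC)c(OC)c2)ccc1OCc1ccccc1 | intermediate (not isolated)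
16 | (3S,4S)-3-{[4-(benzyloxy)-3-methoxyphenyl]methyl}-4-[(3,4-dimethoxyphenyl)methyl]-3-hydroxyoxolan-2-one | COc1cc(C[C@@]2(O)C(=O)OC[C@@H]2Cc2ccc(OC)c(OC)c2)ccc1OCc1ccccc1 | intermediate
17 | trachelogenin, (3S,4S)-4-[(3,4-dimethoxyphenyl)methyl]-3-hydroxy-3-[(4-hydroxy-3-methoxyphenyl)methyl]oxolan-2-one | COc1cc(C[C@@]2(O)C(=O)OC[C@@H]2Cc2ccc(OC)c(OC)c2)ccc1O | target

**Step count and risks**

Total steps: 8. Longest linear sequence: 7 (steps 1, 2, 3, 5, 6, 7, 8).

Step 6 (proposed new method). The enolate carbon may fail to reach the alkene terminus through the bridged transition state, so that a radical-pair 1,2 shift, fragmentation of the enolate or intermolecular ester condensation takes over. The fallback uses known chemistry, sets out from 5 and 8 and comes back at 16. Anti-Markovnikov hydroboration–oxidation of 5 (9-BBN, THF; NaOH, H2O2) should give 3-(3,4-dimethoxyphenyl)propan-1-ol F1. Acylation with bromoacetyl bromide (NaHCO3, MeCN) gives 3-(3,4-dimethoxyphenyl)propyl 2-bromoacetate F2, and N,N'-ditosylhydrazine with DBU converts it into 3-(3,4-dimethoxyphenyl)propyl 2-diazoacetate F3. The chiral carboxamidate catalyst dirhodium tetrakis[methyl 2-oxo-1-(3-phenylpropanoyl)imidazolidine-4-carboxylate], Rh2(MPPIM)4 (the antipode that gives the R lactone), in CH2Cl2 at 40 °C then closes the lactone at the same ring bond by enantioselective carbenoid insertion into the C–H bond two carbons from the ester oxygen, giving (4R)-4-[(3,4-dimethoxyphenyl)methyl]oxolan-2-one F4. Hydroxylation of its lithium enolate with 2-(phenylsulfonyl)-3-phenyloxaziridine gives (3R,4S)-4-[(3,4-dimethoxyphenyl)methyl]-3-hydroxyoxolan-2-one F5. C-Alkylation of the dianion of F5 (LiN(iPr)2, 2.2 equiv, THF/HMPA, −78 °C) with 8, anti to the C4 substituent, should give 16.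

Step 5. The unsubstituted lactone enolate may undergo a premature sigmatropic shift or self-condensation before it is alkylated, and double alkylation may follow. The fallback sets out from 3 and comes back at 10. Silylation (TBSCl, imidazole, CH2Cl2) gives methyl 2-{[(2R)-1-{[tert-butyl(dimethyl)silyl]oxy}but-3-en-2-yl]oxy}acetate F6. Its open-chain lithium enolate, in which the vinyl group is not held over the enolate carbon, is benzylated with 8 (LiN(SiMe3)2, THF, −78 °C) to methyl 3-[4-(benzyloxy)-3-methoxyphenyl]-2-{[(2R)-1-{[tert-butyl(dimethyl)silyl]oxy}but-3-en-2-yl]oxy}propanoate F7. Camphor-10-sulfonic acid in MeOH removes the silyl group to give methyl 3-[4-(benzyloxy)-3-methoxyphenyl]-2-{[(2R)-1-hydroxybut-3-en-2-yl]oxy}propanoate F8, which is lactonised as in step 2 to (5R)-3-{[4-(benzyloxy)-3-methoxyphenyl]methyl}-5-ethenyl-1,4-dioxan-2-one F9. Cross metathesis of F9 with 5 under the conditions of step 3 gives 10.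

Step 7. Ozone may oxidise the alkoxy-substituted arenes in competition with the alkene, the β-hydroxy aldehyde may fragment by retro-aldol reaction before it is reduced, and borohydride may over-reduce the α-hydroxy ester. The fallback sets out from 13 and comes back at 16. The tertiary hydroxyl is first masked (Me3SiOTf, 2,6-lutidine, CH2Cl2, −78 °C) as (3S,4S)-3-{[4-(benzyloxy)-3-methoxyphenyl]methyl}-4-[(3,4-dimethoxyphenyl)methyl]-3-[(trimethylsilyl)oxy]-4,7-dihydrooxepin-2(3H)-one F10, which removes both the alkoxide needed for retro-aldol cleavage and the hydroxyl that activates the ester towards hydride. Ozonolysis in CH2Cl2/pyridine at −78 °C with a sub-stoichiometric ozone charge, followed by NaBH4 in MeOH, should then give (3S,4S)-3-{[4-(benzyloxy)-3-methoxyphenyl]methyl}-4-[(3,4-dimethoxyphenyl)methyl]-3-[(trimethylsilyl)oxy]oxolan-2-one F11 with loss of ethylene glycol. Treatment with 1 M HCl in THF removes the silyl group to give 16.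

**Further compounds**

F1 | step 6 | 3-(3,4-dimethoxyphenyl)propan-1-ol | OCCCc1ccc(OC)c(OC)c1
F2 | step 6 | 3-(3,4-dimethoxyphenyl)propyl 2-bromoacetate | BrCC(=O)OCCCc1ccc(OC)c(OC)c1
F3 | step 6 | 3-(3,4-dimethoxyphenyl)propyl 2-diazoacetate | [N-]=[N+]=CC(=O)OCCCc1ccc(OC)c(OC)c1
F4 | step 6 | (4R)-4-[(3,4-dimethoxyphenyl)methyl]oxolan-2-one | O=C1C[C@@H](Cc2ccc(OC)c(OC)c2)CO1
F5 | step 6 | (3R,4S)-4-[(3,4-dimethoxyphenyl)methyl]-3-hydroxyoxolan-2-one | O[C@H]1C(=O)OC[C@@H]1Cc1ccc(OC)c(OC)c1
F6 | step 5 | methyl 2-{[(2R)-1-{[tert-butyl(dimethyl)silyl]oxy}but-3-en-2-yl]oxy}acetate | COC(=O)CO[C@H](C=C)CO[Si](C)(C)C(C)(C)C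
F7 | step 5 | methyl 3-[4-(benzyloxy)-3-methoxyphenyl]-2-{[(2R)-1-{[tert-butyl(dimethyl)silyl]oxy}but-3-en-2-yl]oxy}propanoate | COC(=O)C(Cc1ccc(OCc2ccccc2)c(OC)c1)O[C@H](C=C)CO[Si](C)(C)C(C)(C)C
F8 | step 5 | methyl 3-[4-(benzyloxy)-3-methoxyphenyl]-2-{[(2R)-1-hydroxybut-3-en-2-yl]oxy}propanoate | COC(=O)C(Cc1ccc(OCc2ccccc2)c(OC)c1)O[C@H](C=C)CO
F9 | step 5 | (5R)-3-{[4-(benzyloxy)-3-methoxyphenyl]methyl}-5-ethenyl-1,4-dioxan-2-one | O=C1OC[C@@H](C=C)OC1Cc1ccc(OCc2ccccc2)c(OC)c1
F10 | step 7 | (3S,4S)-3-{[4-(benzyloxy)-3-methoxyphenyl]methyl}-4-[(3,4-dimethoxyphenyl)methyl]-3-[(trimethylsilyl)oxy]-4,7-dihydrooxepin-2(3H)-one | COc1cc(C[C@@]2(O[Si](C)(C)C)C(=O)OCC=C[C@@H]2Cc2ccc(OC)c(OC)c2)ccc1OCc1ccccc1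
F11 | step 7 | (3S,4S)-3-{[4-(benzyloxy)-3-methoxyphenyl]methyl}-4-[(3,4-dimethoxyphenyl)methyl]-3-[(trimethylsilyl)oxy]oxolan-2-one | COc1cc(C[C@@]2(O[Si](C)(C)C)C(=O)OC[C@@H]2Cc2ccc(OC)c(OC)c2)ccc1OCc1ccccc1
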